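## Retrosynthetic overview

Numbering: benzene carbons C1–C6 (C1 bears the side chain, C2 and C5 the hydroquinone oxygens, C3 the OMe, C4 the Me); C7 bears the exocyclic CH2, C8 the angelate, C9–C11 are the prenyl carbons.
The target comes from its hydroquinone diether (C2–OMOM, C5–OMe) by oxidative dealkylation to the para-quinone and reduction; both phenol oxygens stay masked through the palladium step.
Key disconnection: the aryl C1–C7 bond and the C8–O(angelate) bond are cut together. C7 carries the benzene ring and the exocyclic CH2 while its neighbour C8 carries the carboxylate, which is the pattern left by adding an aryl group and a carboxylate across the substituted C=C of a terminal allene whose central carbon becomes C7.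
Pieces: an aryl iodide (from 2,4-dimethoxy-3-methylbenzaldehyde by Baeyer–Villiger oxidation, MOM protection and MOM-directed ortho-iodination; the MOM group is kept, which saves a protecting-group exchange), 6-methylhepta-1,2,5-triene (from prenyl bromide by copper-catalysed ethynylation and Crabbé homologation) and angelic acid.
No ring is formed (the benzene ring is bought); the only stereocenter, C8, is set in the three-component coupling by a chiral phosphoramidite on palladium.

Key step: step 6

Assumption: the sense of induction of the phosphoramidite in step 6 cannot be predicted with confidence; the ligand antipode that gives the (S) ester is to be identified in a first run, the mirror-image ligand giving the (R) ester.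

## Route

Step 1
Reactants: 1 2,4-dimethoxy-3-methylbenzaldehyde
Product: 3 2,4-dimethoxy-3-methylphenol, via aryl formate 2 (not isolated)
Conditions: mCPBA, CH2Cl2, 0 °C to rt; then K2CO3, MeOH, rt
Reagents that add atoms: mCPBA, O=C(OO)c1cccc(Cl)c1
Why: Baeyer–Villiger (Dakin-type) oxidation, in which the aryl group made electron-rich by its ortho and para methoxy groups migrates in the Criegee adduct in preference to hydride, and formate 2 is then cleaved by methanolysis.

Step 2
Reactants: 3 2,4-dimethoxy-3-methylphenol
Product: 4 2,4-dimethoxy-1-(methoxymethoxy)-3-methylbenzene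
Conditions: MeOCH2Cl, i-Pr2NEt, CH2Cl2, 0 °C to rt
Reagents that add atoms: chloromethyl methyl ether, COCCl
Why: O-alkylation of the phenol (Williamson-type) installs an acetal that protects the future C2 oxygen and serves as the directing group for step 3.

Step 3
Reactants: 4 2,4-dimethoxy-1-(methoxymethoxy)-3-methylbenzene
Product: 6 1-iodo-3,5-dimethoxy-2-(methoxymethoxy)-4-methylbenzene, via aryllithium 5 (not isolated)
Conditions: n-BuLi, TMEDA, THF, −78 to 0 °C; then I2, −78 °C to rt
Reagents that add atoms: iodine, [I][I]
Why: Directed ortho-metalation, in which OMOM outranks OMe as a director and has only one free ortho position (the future C1), followed by iodination of aryllithium 5 at that carbon.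

Step 4
Reactants: 7 prenyl bromide (1-bromo-3-methylbut-2-ene)
Product: 8 5-methylhex-4-en-1-yne
Conditions: HC≡CMgBr (0.5 M in THF), CuCl (5 mol %), THF, 0 to 50 °C
Reagents that add atoms: ethynylmagnesium bromide, C#C[Mg]Br
Why: Copper-catalysed SN2 allylation of an alkynyl Grignard reagent at the primary carbon of the allylic bromide should give the skipped enyne with the trisubstituted olefin intact.

Step 5
Reactants: 8 5-methylhex-4-en-1-yne
Product: 10 6-methylhepta-1,2,5-triene, via propargylic amine 9 (not isolated)
Conditions: (CH2O)n, CuI (0.5 equiv), Cy2NH, 1,4-dioxane, reflux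
Reagents that add atoms: paraformaldehyde (as formaldehyde), C=O
Why: Crabbé homologation, in which a copper-mediated Mannich condensation gives propargylic amine 9 and a copper-assisted 1,5-hydride shift with loss of the imine delivers the terminal allene, the prenyl olefin being a spectator.

Step 6
Reactants: 6 1-iodo-3,5-dimethoxy-2-(methoxymethoxy)-4-methylbenzene, 10 6-methylhepta-1,2,5-triene, 11 angelic acid ((2Z)-2-methylbut-2-enoic acid)
Product: 14 (3S)-2-[3,5-dimethoxy-2-(methoxymethoxy)-4-methylphenyl]-6-methylhepta-1,5-dien-3-yl (2Z)-2-methylbut-2-enoate, via caesium angelate 12 (not isolated), via allylpalladium iodide complex 13 (not isolated)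
Conditions: Pd2(dba)3 (2.5 mol %), BINOL-derived N,N-bis(1-phenylethyl)phosphoramidite (single enantiomer, 10 mol %), Cs2CO3 (1.5 equiv), 10 and 11 (1.5 equiv each), THF, 40 °C, sealed tube, argon
Reagents that add atoms: none
Why: Proposed new method: oxidative addition of the C–I bond of 6 to the zerovalent palladium–phosphoramidite catalyst, then syn carbopalladation of the terminal C=C of allene 10, puts the aryl group on the central allene carbon (C1–C7 bond) and gives the 2-aryl-1-alkyl allyl complex 13 of divalent palladium, which carboxylate 12 attacks at the substituted terminus C8 on the face opposite to the metal (C8–O bond) with release of zerovalent palladium. The closest known reaction types are the palladium-catalysed three-component coupling of aryl halides, 1,2-dienes and amine, malonate or phenoxide nucleophiles, which normally ends at the unsubstituted allyl terminus, and the rhodium–diphosphine-catalysed branched, enantioselective addition of carboxylic acids to terminal allenes; the combination of aryl insertion with branched, enantioselective carboxylate capture is not established. No ring is closed. The C8 stereocenter is controlled by the chiral ligand alone, since the two diastereomeric allyl complexes exchange faces rapidly by η3–η1–η3 slippage through the CH2 terminus and the (S) ester is drawn from the faster-reacting one (Curtin–Hammett control). The step needs insertion at the allene in preference to the trisubstituted prenyl and angelate olefins (secured by the far higher reactivity of the cumulated π bond), aryl transfer to the central carbon (inherent to allene carbopalladation) and C–O bond formation at C8 instead of the methylene terminus, for which the substrate offers the 2-aryl group, twisted by its ortho OMOM substituent, that pushes the C8 chain into the anti position with a longer, more electrophilic Pd–C8 bond, while the π-acidic monodentate ligand and the hard carboxylate favour charge-controlled attack at the more substituted carbon. Both phenol oxygens are masked so that no ortho phenoxide can trap 13 intramolecularly, the acid enters only as a carboxylate so its Z olefin is never activated toward isomerisation, and the reaction is to be stopped as soon as 6 is consumed because the branched ester can re-ionise.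

Step 7
Reactants: 14 (3S)-2-[3,5-dimethoxy-2-(methoxymethoxy)-4-methylphenyl]-6-methylhepta-1,5-dien-3-yl (2Z)-2-methylbut-2-enoate
Product: 15 (3S)-2-(5-methoxy-4-methyl-3,6-dioxocyclohexa-1,4-dien-1-yl)-6-methylhepta-1,5-dien-3-yl (2Z)-2-methylbut-2-enoate
Conditions: (NH4)2Ce(NO3)6 (2.5 equiv), MeCN/H2O 3:1, 0 °C, 10 min
Reagents that add atoms: water, O
Why: Oxidative dealkylation of a hydroquinone diether by tetravalent cerium, in which the arene radical cation is trapped by water at the para-related C2 and C5 so that the MOM and methyl groups leave and the para-quinone forms (prior acid-induced loss of the MOM group in the acidic medium would lead to the same quinone), while the C3 methoxy group, the olefins and the angelate should survive the short exposure at 0 °C.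

Step 8
Reactants: 15 (3S)-2-(5-methoxy-4-methyl-3,6-dioxocyclohexa-1,4-dien-1-yl)-6-methylhepta-1,5-dien-3-yl (2Z)-2-methylbut-2-enoate
Product: 16 (3S)-2-(2,5-dihydroxy-3-methoxy-4-methylphenyl)-6-methylhepta-1,5-dien-3-yl (2Z)-2-methylbut-2-enoate
Conditions: Na2S2O4, EtOAc/H2O, rt, argon
Reagents that add atoms: none
Why: Two-electron reduction of the quinone by Na2S2O4 in a neutral two-phase system should give the hydroquinone without touching the allylic angelate, its Z olefin or the C8 stereocenter.

## Compound list

1 | 2,4-dimethoxy-3-methylbenzaldehyde | O=Cc1ccc(OC)c(C)c1OC | starting material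
2 | 2,4-dimethoxy-3-methylphenyl formate | O=COc1ccc(OC)c(C)c1OC | intermediate
3 | 2,4-dimethoxy-3-methylphenol | Oc1ccc(OC)c(C)c1OC | intermediate
4 | 2,4-dimethoxy-1-(methoxymethoxy)-3-methylbenzene | COCOc1ccc(OC)c(C)c1OC | intermediate
5 | [3,5-dimethoxy-2-(methoxymethoxy)-4-methylphenyl]lithium | COCOc1c([Li])cc(OC)c(C)c1OC | intermediate
6 | 1-iodo-3,5-dimethoxy-2-(methoxymethoxy)-4-methylbenzene | COCOc1c(I)cc(OC)c(C)c1OC | intermediate
7 | prenyl bromide (1-bromo-3-methylbut-2-ene) | CC(C)=CCBr | starting material
8 | 5-methylhex-4-en-1-yne | C#CCC=C(C)C | intermediate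
9 | N,N-dicyclohexyl-6-methylhept-5-en-2-yn-1-amine | CC(C)=CCC#CCN(C1CCCCC1)C1CCCCC1 | intermediate
10 | 6-methylhepta-1,2,5-triene | C=C=CCC=C(C)C | intermediate
11 | angelic acid, (2Z)-2-methylbut-2-enoic acid | C/C=C(/C)C(=O)O | starting material
12 | caesium angelate, caesium (2Z)-2-methylbut-2-enoate | C/C=C(/C)C(=O)[O-].[Cs+] | intermediate
13 | iodo{2-[3,5-dimethoxy-2-(methoxymethoxy)-4-methylphenyl]-6-methylhepta-1,5-dien-3-yl}palladium, the 2-aryl-1-alkyl allyl complex of divalent palladium drawn in its C8-bonded η1 form, phosphoramidite not shown | C=C(c1cc(OC)c(C)c(OC)c1OCOC)C([Pd]I)CC=C(C)C | intermediate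
14 | (3S)-2-[3,5-dimethoxy-2-(methoxymethoxy)-4-methylphenyl]-6-methylhepta-1,5-dien-3-yl (2Z)-2-methylbut-2-enoate | C=C(c1cc(OC)c(C)c(OC)c1OCOC)[C@H](CC=C(C)C)OC(=O)/C(C)=C\C | intermediate
15 | (3S)-2-(5-methoxy-4-methyl-3,6-dioxocyclohexa-1,4-dien-1-yl)-6-methylhepta-1,5-dien-3-yl (2Z)-2-methylbut-2-enoate | C=C(C1=CC(=O)C(C)=C(OC)C1=O)[C@H](CC=C(C)C)OC(=O)/C(C)=C\C | intermediate
16 | (3S)-2-(2,5-dihydroxy-3-methoxy-4-methylphenyl)-6-methylhepta-1,5-dien-3-yl (2Z)-2-methylbut-2-enoate | C=C(c1cc(O)c(C)c(OC)c1O)[C@H](CC=C(C)C)OC(=O)/C(C)=C\C | target

## Step count and risks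

Total step count: 8. Longest linear sequence: 6 steps (steps 1, 2, 3, 6, 7, 8 from aldehyde 1); the allene branch is 2 steps.

Steps most likely to fail:

1. Step 6 (Proposed new method). The carboxylate may attack the unsubstituted methylene terminus and give the linear ester. The branched ester may re-ionise and lose regio- and enantiopurity. The allyl complex may undergo β-hydride elimination toward a conjugated triene. Facial discrimination by the ligand may be poor.
Fallback by known chemistry, from 6 and 11 back to 14: the C1–C7 bond would be made by Stille coupling and the C8 stereocenter by ketone transfer hydrogenation. Commercial 4-methylpent-3-enoic acid would be converted (1,1'-carbonyldiimidazole, then MeNHOMe·HCl, CH2Cl2) into N-methoxy-N,4-dimethylpent-3-enamide F1. Addition of lithium (trimethylsilyl)acetylide (THF, −78 °C) would give 6-methyl-1-(trimethylsilyl)hept-5-en-1-yn-3-one F2. Base-free Noyori asymmetric transfer hydrogenation (RuCl(p-cymene)[(S,S)-TsDPEN], i-PrOH, rt) would give (3S)-6-methyl-1-(trimethylsilyl)hept-5-en-1-yn-3-ol F3; the (S) sense is expected by analogy with other alkynyl ketones and would have to be confirmed. K2CO3 in MeOH would give (3S)-6-methylhept-5-en-1-yn-3-ol F4. Molybdenum-catalysed α-selective hydrostannation (Bu3SnH, Mo(CO)3(CNtBu)3, THF, 55 °C) would give (3S)-6-methyl-2-(tributylstannyl)hepta-1,5-dien-3-ol F5. Stille coupling with 6 (Pd(PPh3)4, CuI, CsF, DMF, 45 °C) would give (3S)-2-[3,5-dimethoxy-2-(methoxymethoxy)-4-methylphenyl]-6-methylhepta-1,5-dien-3-ol F6. Yamaguchi-type acylation with (2Z)-2-methylbut-2-enoic 2,4,6-trichlorobenzoic anhydride F7, made from 11 and 2,4,6-trichlorobenzoyl chloride (Et3N, toluene), at 75 °C would give 14 with retention at C8 and is expected to keep the Z acyl geometry.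

2. Step 7. The one-electron oxidant may attack the electron-rich styrene or prenyl olefin, may remove the C3 methyl group toward an ortho-quinone, or the vinyl quinone may decompose during work-up.
Fallback, from 14 back to 15: the MOM ether would be cleaved chemoselectively (TMSOTf, 2,2'-bipyridyl, CH2Cl2, 0 °C; then H2O) to (3S)-2-(2-hydroxy-3,5-dimethoxy-4-methylphenyl)-6-methylhepta-1,5-dien-3-yl (2Z)-2-methylbut-2-enoate F8. This free para-methoxyphenol would then be oxidised in a two-electron process with PhI(OAc)2 in MeCN/H2O at 0 °C to quinone 15.

3. Step 4. The acetylide may attack the tertiary carbon (SN2′), acetylene may be alkylated twice, and the volatile enyne may be lost on removal of THF.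
Fallback, from 7 back to 10 (it also bypasses step 5): coupling of 7 with propargyl alcohol (CuI, NaI, K2CO3, DMF, rt) would give the non-volatile 6-methylhept-5-en-2-yn-1-ol F9. A Myers allene synthesis would follow: Mitsunobu alkylation of 2-nitrobenzenesulfonylhydrazide (PPh3, DEAD, THF, −15 °C) would give N-(6-methylhept-5-en-2-yn-1-yl)-2-nitrobenzenesulfonohydrazide F10. On warming to rt this would lose the sulfinic acid to give (6-methylhept-5-en-2-yn-1-yl)diazene F11, whose retro-ene loss of dinitrogen would deliver allene 10.

Further compounds
F1 | step 6 | N-methoxy-N,4-dimethylpent-3-enamide | CON(C)C(=O)CC=C(C)C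
F2 | step 6 | 6-methyl-1-(trimethylsilyl)hept-5-en-1-yn-3-one | C[Si](C)(C)C#CC(=O)CC=C(C)C
F3 | step 6 | (3S)-6-methyl-1-(trimethylsilyl)hept-5-en-1-yn-3-ol | C[Si](C)(C)C#C[C@H](CC=C(C)C)O
F4 | step 6 | (3S)-6-methylhept-5-en-1-yn-3-ol | C#C[C@H](CC=C(C)C)O
F5 | step 6 | (3S)-6-methyl-2-(tributylstannyl)hepta-1,5-dien-3-ol | C=C([Sn](CCCC)(CCCC)CCCC)[C@H](CC=C(C)C)O
F6 | step 6 | (3S)-2-[3,5-dimethoxy-2-(methoxymethoxy)-4-methylphenyl]-6-methylhepta-1,5-dien-3-ol | C=C(c1cc(OC)c(C)c(OC)c1OCOC)[C@H](CC=C(C)C)O
F7 | step 6 | (2Z)-2-methylbut-2-enoic 2,4,6-trichlorobenzoic anhydride | C/C=C(/C)C(=O)OC(=O)c1c(Cl)cc(Cl)cc1Cl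
F8 | step 7 | (3S)-2-(2-hydroxy-3,5-dimethoxy-4-methylphenyl)-6-methylhepta-1,5-dien-3-yl (2Z)-2-methylbut-2-enoate | C=C(c1cc(OC)c(C)c(OC)c1O)[C@H](CC=C(C)C)OC(=O)/C(C)=C\C
F9 | step 4 | 6-methylhept-5-en-2-yn-1-ol | OCC#CCC=C(C)C
F10 | step 4 | N-(6-methylhept-5-en-2-yn-1-yl)-2-nitrobenzenesulfonohydrazide | NN(CC#CCC=C(C)C)S(=O)(=O)c1ccccc1[N+](=O)[O-]
F11 | step 4 | (6-methylhept-5-en-2-yn-1-yl)diazene | N=NCC#CCC=C(C)C
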